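**Strategy**

The route rests on making the two benzylic C7–O bonds of the terminal units A and E last. Rings A and E are the only free phenols, and each stands para to a C7 methylene flanked by the C8 aryloxy stereocentre and the C9 hydroxyl. Oxidising the hexaol precursor therefore gives quinone methides at exactly these two carbons, and a boron tether on each C9 oxygen returns oxygen to C7 from within, setting 7R (unit A) and 7S (unit E) in one operation. The precursor is the 7A,7E-dideoxy target: (+)-syringaresinol carrying 7-deoxy unit A on ring B and the threo unit D/7-deoxy unit E chain on ring C.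

Key step: step 15

Remarks on the chemistry:
- Locants: C7, C8, C9 are the benzylic, central and terminal carbons of each propane unit, with the unit letter appended. Rings B and C are the syringyl rings of the furofuran; ring B carries unit A, ring C carries unit D, and ring D carries unit E.
- C8 of units A and E are of opposite sense. Unit A is attached with inversion and unit E with retention, so one carbinol, made from (S)-benzyl glycidyl ether alone, serves both; the (R)-epoxide is not needed.
- With the chain Ar–C7–C8–C9 drawn zigzag, syn (aldol sense) equals threo and anti equals erythro. Unit D is threo (7S,8S); units A and E are erythro.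
- C8 of units A and E changes descriptor between the precursor and the target only because C7 gains priority on hydroxylation; no bond at C8 is touched.
- Assumption: racemic syringaresinol is resolved by chiral chromatography, and the (7S,8R,7′S,8′R) antipode is taken to be the dextrorotatory one; the descriptors define the compound.

**Route**

Step 1
Reactants: 1 syringaldehyde; 2 ethyl (triphenylphosphoranylidene)acetate
Product: 3 ethyl (E)-sinapate
Conditions: toluene, 90 °C
Reagents that add atoms: none
Why: Wittig olefination with a stabilised ylide tolerates the free phenol and should give the E-cinnamate ester.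

Step 2
Reactants: 3 ethyl (E)-sinapate
Product: 4 sinapyl alcohol
Conditions: i-Bu2AlH (4 equiv), toluene, −78 → 0 °C; aq. potassium sodium tartrate
Reagents that add atoms: none
Why: Hydride 1,2-reduction of an α,β-unsaturated ester by i-Bu2AlH should stop at the allylic alcohol, the extra equivalents covering the acidic phenol, and leaves the E-alkene untouched.

Step 3
Reactants: 4 sinapyl alcohol (two molecules)
Product: 6 racemic syringaresinol, via bis(quinone methide) 5 (not isolated)
Conditions: FeCl3·6H2O (1.1 equiv), acetone/H2O, rt, dilute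
Reagents that add atoms: none
Why: Oxidative phenol coupling (dehydrodimerisation): one-electron oxidation gives the sinapyl radical, whose methoxy-blocked ortho positions leave β–β coupling as the main path, and the two C9 hydroxyls of 5 then add to the quinone methide carbons to close the cis-fused bicycle with exo aryl groups, as the racemate because nothing chiral is present.

Step 4
Reactants: 6 racemic syringaresinol
Product: 7 (+)-syringaresinol
Conditions: preparative HPLC, cellulose tris(3,5-dimethylphenylcarbamate) phase, hexane/EtOH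
Reagents that add atoms: none
Why: Resolution by chromatography on a chiral stationary phase separates the enantiomers without touching a bond, the (7S,8R,7′S,8′R) antipode being recognised by its positive rotation and the other set aside.

Step 5
Reactants: 8 4-bromo-2-methoxyphenol
Product: 9 1-(benzyloxy)-4-bromo-2-methoxybenzene
Conditions: BnBr, K2CO3, acetone, reflux
Reagents that add atoms: benzyl bromide, BrCc1ccccc1
Why: Williamson ether synthesis; the benzyl ether protects the phenol through the organometallic and strongly basic steps and is removed with the other benzyl groups in step 14.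

Step 6
Reactants: 9 1-(benzyloxy)-4-bromo-2-methoxybenzene; 10 (S)-benzyl glycidyl ether
Product: 12 (2S)-1-(benzyloxy)-3-[4-(benzyloxy)-3-methoxyphenyl]propan-2-ol, via aryl Grignard reagent 11 (not isolated)
Conditions: Mg, THF, 40 °C; then CuI (10 mol%), 10, THF, −30 → 0 °C; aq. NH4Cl
Reagents that add atoms: none
Why: Copper-catalysed Grignard opening of a terminal epoxide takes place at the CH2 carbon, so the epoxide stereocentre is carried unchanged into the (S)-carbinol.

Step 7
Reactants: 12 (S)-carbinol; 13 4-fluoro-3-methoxybenzonitrile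
Product: 14 4-{[(2S)-1-(benzyloxy)-3-[4-(benzyloxy)-3-methoxyphenyl]propan-2-yl]oxy}-3-methoxybenzonitrile
Conditions: NaH, DMF, 0 °C; then 13, 0 °C → rt
Reagents that add atoms: none
Why: Nucleophilic aromatic substitution (addition–elimination) of the fluoride para to the nitrile by the sodium alkoxide; the C8–O bond of the carbinol is not broken, so C8 of unit E keeps its configuration (S).

Step 8
Reactants: 14 nitrile ether
Product: 16 4-{[(2S)-1-(benzyloxy)-3-[4-(benzyloxy)-3-methoxyphenyl]propan-2-yl]oxy}-3-methoxybenzaldehyde, via aldimine 15 (not isolated)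
Conditions: i-Bu2AlH (1.2 equiv), CH2Cl2, −78 °C; then aq. potassium sodium tartrate, rt
Reagents that add atoms: water, O
Why: Partial reduction of a nitrile: one hydride adds to give an N-aluminio imine that does not react further at low temperature and is hydrolysed through 15 to the aldehyde on work-up, the ethers being inert.

Step 9
Reactants: 17 (R)-4-benzyl-1,3-oxazolidin-2-one; 18 chloroacetyl chloride
Product: 19 (4R)-4-benzyl-3-(chloroacetyl)-1,3-oxazolidin-2-one
Conditions: n-BuLi, THF, −78 °C; then 18, −78 → 0 °C
Reagents that add atoms: none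
Why: N-acylation of the lithiated oxazolidinone by an acid chloride is much faster at low temperature than displacement of the α-chloride, and the auxiliary stereocentre is not involved.

Step 10
Reactants: 7 (+)-syringaresinol (2.5 equiv); 12 (S)-carbinol
Product: 20 mono-ether of (+)-syringaresinol carrying benzyl-protected 7-deoxy unit A (8A R) on the ring B oxygen
Conditions: PPh3, DIAD, THF, 0 °C → rt
Reagents that add atoms: none
Why: Mitsunobu etherification: the syringyl phenol (pKa about 10) is the pronucleophile and displaces the oxyphosphonium group by SN2 with inversion, turning the (S)-carbinol into the (R)-configured C8 of unit A, while the excess of the C2-symmetric diphenol, whose two hydroxyls are equivalent, favours the mono-ether and is recovered.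

Step 11
Reactants: 20 mono-ether; 19 chloroacetyl imide
Product: 21 aryloxyacetyl imide (ring C oxygen–CH2–C(=O)–N of the (R)-auxiliary)
Conditions: K2CO3, NaI (cat.), acetone, 40 °C
Reagents that add atoms: none
Why: Williamson alkylation of the phenoxide at the α-halo carbonyl carbon, accelerated by iodide exchange, should outrun acyl transfer from the imide to the hindered 2,6-dimethoxyphenoxide.

Step 12
Reactants: 21 aryloxyacetyl imide; 16 aldehyde
Product: 23 syn-aldol adduct (2R,3S), via dibutylboron Z-enolate 22 (not isolated)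
Conditions: Bu2BOTf, i-Pr2NEt, CH2Cl2, −78 → 0 °C; then 16, −78 → 0 °C; pH 7 buffer (NaH2PO4/Na2HPO4), MeOH, H2O2, 0 °C
Reagents that add atoms: none
Why: Evans syn-aldol reaction: the Z-boron enolate reacts with the aldehyde through a closed chair transition state on the enolate face left open by the benzyl group of the (R)-auxiliary, which should set C8 and C7 of unit D together as the syn (2R,3S) adduct, that is the threo 7S,8S arrangement once C9 is reduced.

Step 13
Reactants: 23 aldol adduct
Product: 24 tetra-O-benzyl ether of the 7A,7E-dideoxy target (unit D 7S,8S diol)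
Conditions: LiBH4, MeOH (1 equiv), THF, 0 °C
Reagents that add atoms: none
Why: Reductive cleavage of the N-acyloxazolidinone: hydride attacks the exocyclic carbonyl to give the primary alcohol and release the auxiliary faster than enolisation or retro-aldol, so C7 and C8 of unit D are kept.

Step 14
Reactants: 24 tetra-O-benzyl ether
Product: 25 7A,7E-dideoxy target (hexaol precursor)
Conditions: H2 (1 atm), Pd/C, EtOAc/EtOH, rt
Reagents that add atoms: none
Why: Catalytic hydrogenolysis removes the two aryl and two primary alkyl benzyl ethers under neutral conditions, under which the benzylic C–O bonds of the furofuran and of unit D, all on non-phenolic 4-alkoxyaryl rings, are expected to react far more slowly.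

Step 15
Reactants: 25 7A,7E-dideoxy target
Product: 29 target CNP0316493.3, via tris(boronate) 26 (not isolated), via bis(quinone methide) 27 (not isolated), via tris(dioxaborinane) 28 (not isolated)
Conditions: PhB(OH)2 (4 equiv), 4 Å MS, CH2Cl2/MeCN, rt; then Ag2O (6 equiv), dark, rt, 2 mM; then Et3N (0.2 equiv), 0 °C → rt; filter; aq. D-sorbitol/NaHCO3
Reagents that add atoms: phenylboronic acid, OB(O)c1ccccc1
Why: Proposed new method: Ag2O takes two electrons and the O–H and C7–H hydrogens from each 4-alkyl-2-methoxyphenol (rings A and E) to give bis(quinone methide) 27, while rings B, C and D are phenol ethers and cannot follow this path; in each unit the C9–O–B(Ph)–OH hemiester, turned into a nucleophilic boronate by the amine, then adds through its B–OH oxygen to C7 and re-aromatises the ring. The closest known reactions are the Ag2O oxidation of 4-alkyl-2-methoxyphenols to quinone methides, the hydration of such quinone methides in arylglycerol β-aryl ethers and the amine-promoted oxa-conjugate addition of boronic acid hemiesters to hydroxy enones; their union on an 8-aryloxy-9-hydroxy quinone methide, twice in one molecule, is untested. Each addition closes a transient six-membered 1,3,2-dioxaborinane in the 6-exo-trig mode (the C7=C1 bond lies outside the new ring), and these rings are opened again on work-up, so no ring is built. Each new C7 centre is set by its C8 neighbour: allylic strain holds H8 in the plane of the quinone methide, the boron-bound oxygen arrives from the face of C9, and in the chair the former ring and the C8 aryloxy group are both equatorial, which gives the trans boronate, that is erythro, 7R in unit A and 7S in unit E. The step needs chemoselectivity (only the two free phenols are oxidised, and the unit D diol is held as its cyclic boronate), site selectivity (C7 is the only carbon para to a free phenol) and erythro selectivity (intramolecular delivery must outrun addition of the water formed, which the molecular sieves keep low).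

**Compound list**

1 | syringaldehyde (4-hydroxy-3,5-dimethoxybenzaldehyde) | COc1cc(C=O)cc(OC)c1O | starting material
2 | ethyl (triphenylphosphoranylidene)acetate | CCOC(=O)C=P(c1ccccc1)(c1ccccc1)c1ccccc1 | starting material
3 | ethyl (E)-sinapate, ethyl (2E)-3-(4-hydroxy-3,5-dimethoxyphenyl)prop-2-enoate | CCOC(=O)/C=C/c1cc(OC)c(O)c(OC)c1 | intermediate
4 | sinapyl alcohol, (2E)-3-(4-hydroxy-3,5-dimethoxyphenyl)prop-2-en-1-ol | OC/C=C/c1cc(OC)c(O)c(OC)c1 | intermediate
5 | β–β-coupled bis(quinone methide), 2,3-bis(hydroxymethyl)-1,4-bis(3,5-dimethoxy-4-oxocyclohexa-2,5-dien-1-ylidene)butane, racemic (2R*,3R*), drawn as the 2R,3R form | OC[C@H](C=C1C=C(OC)C(=O)C(OC)=C1)[C@@H](C=C1C=C(OC)C(=O)C(OC)=C1)CO | intermediate (not isolated)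
6 | racemic syringaresinol, 2,6-bis(4-hydroxy-3,5-dimethoxyphenyl)-3,7-dioxabicyclo[3.3.0]octane, cis-fused with exo aryl groups; SMILES shows the 7S,8R,7′S,8′R enantiomer, the mirror image being present in equal amount | COc1cc([C@H]2OC[C@H]3[C@@H]2CO[C@@H]3c2cc(OC)c(O)c(OC)c2)cc(OC)c1O | intermediate
7 | (+)-syringaresinol, single (7S,8R,7′S,8′R) enantiomer | COc1cc([C@H]2OC[C@H]3[C@@H]2CO[C@@H]3c2cc(OC)c(O)c(OC)c2)cc(OC)c1O | intermediate
8 | 4-bromo-2-methoxyphenol | COc1cc(Br)ccc1O | starting material
9 | 1-(benzyloxy)-4-bromo-2-methoxybenzene | COc1cc(Br)ccc1OCc1ccccc1 | intermediate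
10 | (S)-benzyl glycidyl ether, (2S)-2-[(benzyloxy)methyl]oxirane | C(OCc1ccccc1)[C@@H]1CO1 | starting material
11 | [4-(benzyloxy)-3-methoxyphenyl]magnesium bromide | COc1cc([Mg]Br)ccc1OCc1ccccc1 | intermediate (not isolated)
12 | (2S)-1-(benzyloxy)-3-[4-(benzyloxy)-3-methoxyphenyl]propan-2-ol | COc1cc(C[C@H](O)COCc2ccccc2)ccc1OCc1ccccc1 | intermediate
13 | 4-fluoro-3-methoxybenzonitrile | COc1cc(C#N)ccc1F | starting material
14 | 4-{[(2S)-1-(benzyloxy)-3-[4-(benzyloxy)-3-methoxyphenyl]propan-2-yl]oxy}-3-methoxybenzonitrile | N#Cc1ccc(O[C@H](COCc2ccccc2)Cc2ccc(OCc3ccccc3)c(OC)c2)c(OC)c1 | intermediate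
15 | N-unsubstituted aldimine of 16 (ArCH=NH, same 2S side chain) | N=Cc1ccc(O[C@H](COCc2ccccc2)Cc2ccc(OCc3ccccc3)c(OC)c2)c(OC)c1 | intermediate (not isolated)
16 | 4-{[(2S)-1-(benzyloxy)-3-[4-(benzyloxy)-3-methoxyphenyl]propan-2-yl]oxy}-3-methoxybenzaldehyde | O=Cc1ccc(O[C@H](COCc2ccccc2)Cc2ccc(OCc3ccccc3)c(OC)c2)c(OC)c1 | intermediate
17 | (R)-4-benzyl-1,3-oxazolidin-2-one | O=C1OC[C@@H](Cc2ccccc2)N1 | starting material
18 | chloroacetyl chloride | ClCC(Cl)=O | starting material
19 | (4R)-4-benzyl-3-(chloroacetyl)-1,3-oxazolidin-2-one | O=C1OC[C@@H](Cc2ccccc2)N1C(=O)CCl | intermediate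
20 | (+)-syringaresinol mono-ether: ring B O4 bonded to C8 of unit A as the (2R)-1-(benzyloxy)-3-[4-(benzyloxy)-3-methoxyphenyl]propan-2-yl group; ring C phenol free; core 7S,8R,7′S,8′R | COc1cc(C[C@H](COCc2ccccc2)Oc2c(OC)cc([C@H]3OC[C@H]4[C@@H]3CO[C@@H]4c3cc(OC)c(O)c(OC)c3)cc2OC)ccc1OCc1ccccc1 | intermediate
21 | 20 with the ring C oxygen alkylated as ArO–CH2–C(=O)–N of (4R)-4-benzyl-1,3-oxazolidin-2-one | COc1cc(C[C@H](COCc2ccccc2)Oc2c(OC)cc([C@H]3OC[C@H]4[C@@H]3CO[C@@H]4c3cc(OC)c(OCC(=O)N4C(=O)OC[C@H]4Cc4ccccc4)c(OC)c3)cc2OC)ccc1OCc1ccccc1 | intermediate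
22 | dibutylboron Z-enolate of 21 (aryloxy and OBBu2 cis) | COc1cc(C[C@H](COCc2ccccc2)Oc2c(OC)cc([C@H]3OC[C@H]4[C@@H]3CO[C@@H]4c3cc(OC)c(O/C=C(\OB(CCCC)CCCC)N4C(=O)OC[C@H]4Cc4ccccc4)c(OC)c3)cc2OC)ccc1OCc1ccccc1 | intermediate (not isolated)
23 | syn-aldol adduct: (4R)-auxiliary imide of the (2R,3S)-2-(ring C aryloxy)-3-hydroxy-3-(ring D aryl)propanoic acid; ring D carries benzyl-protected 7-deoxy unit E (8E S) on O4; unit A as in 20 | COc1cc(C[C@H](COCc2ccccc2)Oc2c(OC)cc([C@H]3OC[C@H]4[C@@H]3CO[C@@H]4c3cc(OC)c(O[C@@H](C(=O)N4C(=O)OC[C@H]4Cc4ccccc4)[C@@H](O)c4ccc(O[C@H](COCc5ccccc5)Cc5ccc(OCc6ccccc6)c(OC)c5)c(OC)c4)c(OC)c3)cc2OC)ccc1OCc1ccccc1 | intermediate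
24 | tetra-O-benzyl ether of 25 (benzyl on O4 of rings A and E and on O9 of units A and E); 8A R, 7D S, 8D S, 8E S | COc1cc(C[C@H](COCc2ccccc2)Oc2c(OC)cc([C@H]3OC[C@H]4[C@@H]3CO[C@@H]4c3cc(OC)c(O[C@@H](CO)[C@@H](O)c4ccc(O[C@H](COCc5ccccc5)Cc5ccc(OCc6ccccc6)c(OC)c5)c(OC)c4)c(OC)c3)cc2OC)ccc1OCc1ccccc1 | intermediate
25 | 7A,7E-dideoxy target (C7 is CH2 in units A and E); 8A R, 7D S, 8D S, 8E S; core 7S,8R,7′S,8′R; six free hydroxyls | COc1cc(C[C@H](CO)Oc2c(OC)cc([C@H]3OC[C@H]4[C@@H]3CO[C@@H]4c3cc(OC)c(O[C@@H](CO)[C@@H](O)c4ccc(O[C@H](CO)Cc5ccc(O)c(OC)c5)c(OC)c4)c(OC)c3)cc2OC)ccc1O | intermediate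
26 | tris(phenylboronate) of 25: B(Ph)OH hemiesters on O9 of units A and E, cyclic 2-phenyl-1,3,2-dioxaborinane across O7 and O9 of unit D | COc1cc(C[C@H](COB(O)c2ccccc2)Oc2c(OC)cc([C@H]3OC[C@H]4[C@@H]3CO[C@@H]4c3cc(OC)c(O[C@H]4COB(c5ccccc5)O[C@H]4c4ccc(O[C@H](COB(O)c5ccccc5)Cc5ccc(O)c(OC)c5)c(OC)c4)c(OC)c3)cc2OC)ccc1O | intermediate (not isolated)
27 | bis(quinone methide) of 26: rings A and E as 3-methoxy-4-oxocyclohexa-2,5-dien-1-ylidenes with exocyclic C1=C7 bonds (geometric isomers not specified) | COC1=CC(=C[C@H](COB(O)c2ccccc2)Oc2c(OC)cc([C@H]3OC[C@H]4[C@@H]3CO[C@@H]4c3cc(OC)c(O[C@H]4COB(c5ccccc5)O[C@H]4c4ccc(O[C@H](COB(O)c5ccccc5)C=C5C=CC(=O)C(OC)=C5)c(OC)c4)c(OC)c3)cc2OC)C=CC1=O | intermediate (not isolated)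
28 | tris(2-phenyl-1,3,2-dioxaborinane) of the target: O7/O9 boronates in units A, D and E; aryl and aryloxy trans in A and E, cis in D | COc1cc([C@H]2OB(c3ccccc3)OC[C@@H]2Oc2c(OC)cc([C@H]3OC[C@H]4[C@@H]3CO[C@@H]4c3cc(OC)c(O[C@H]4COB(c5ccccc5)O[C@H]4c4ccc(O[C@@H]5COB(c6ccccc6)O[C@H]5c5ccc(O)c(OC)c5)c(OC)c4)c(OC)c3)cc2OC)ccc1O | intermediate (not isolated)
29 | CNP0316493.3: (+)-syringaresinol with erythro guaiacylglycerol unit A (7R,8S) bonded through C8 to O4 of ring B, and threo unit D (7S,8S) bonded through C8 to O4 of ring C, ring D O4 carrying erythro unit E (7S,8R) through C8 | COc1cc([C@@H](O)[C@H](CO)Oc2c(OC)cc([C@H]3OC[C@H]4[C@@H]3CO[C@@H]4c3cc(OC)c(O[C@@H](CO)[C@@H](O)c4ccc(O[C@H](CO)[C@@H](O)c5ccc(O)c(OC)c5)c(OC)c4)c(OC)c3)cc2OC)ccc1O | target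

**Count and risks**

Total step count: 15. Longest linear sequence: 10 steps (steps 1–4 and 10–15, from syringaldehyde).

Steps most likely to fail:

1. Step 15 (proposed new method). The quinone methides may be consumed by paths that outrun boron delivery: tautomerisation to the C7=C8 enol ether, unselective hydration by the water formed, or phenoxyl radical coupling on rings A and E during the silver oxidation. Delivery may also show poor facial selectivity. Fallback with known chemistry, setting out from 25: DDQ in aqueous dioxane at 0 °C should oxidise only the two methylenes para to free phenols, through the same quinone methides, hydration and a second oxidation, to give 7A,7E-diketone F1. The non-phenolic unit D alcohol reacts much more slowly, and the mixture is kept cold and neutral to avoid epimerisation at C8. Chelation-controlled reduction with Zn(BH4)2 in Et2O/THF at −20 °C, with hydride arriving on the zinc chelate of the ketone and C8 aryloxy oxygens from the side away from C9, should favour the erythro carbinols. The fallback comes back to the route at 29 after chromatographic removal of threo isomers.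

2. Step 10. Steric hindrance at the 2,6-dimethoxyphenol and at the secondary carbinol may divert the oxyphosphonium salt to elimination towards the styrene or leave it unreacted, and over-etherification to the bis-ether may compete. Fallback, setting out from 12: mesylation (MsCl, Et3N, CH2Cl2, 0 °C) gives (2S)-mesylate F2. SN2 displacement with inversion by the cesium phenoxide of 7 (7 in excess, Cs2CO3, DMF, 50 °C) comes back to the route at 20.

3. Step 11. Acyl transfer from the imide to the phenoxide (loss of the auxiliary) or base-induced decomposition of the α-halo imide may compete with O-alkylation. Fallback, setting out from 20: alkylation with methyl bromoacetate (K2CO3, acetone) gives methyl aryloxyacetate F3, and saponification (LiOH, THF/H2O) gives aryloxyacetic acid F4. Activation as pivalic mixed anhydride F5 (t-BuCOCl, Et3N, THF, −20 °C) and N-acylation of 17 in the presence of LiCl comes back to the route at 21.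

**Further compounds**

F1 | step 15 | 7A,7E-diketone of 25 (C7=O in units A and E; all other atoms and stereocentres as in 25) | COc1cc(C(=O)[C@H](CO)Oc2c(OC)cc([C@H]3OC[C@H]4[C@@H]3CO[C@@H]4c3cc(OC)c(O[C@@H](CO)[C@@H](O)c4ccc(O[C@H](CO)C(=O)c5ccc(O)c(OC)c5)c(OC)c4)c(OC)c3)cc2OC)ccc1O
F2 | step 10 | (2S)-1-(benzyloxy)-3-[4-(benzyloxy)-3-methoxyphenyl]propan-2-yl methanesulfonate | COc1cc(C[C@H](OS(C)(=O)=O)COCc2ccccc2)ccc1OCc1ccccc1
F3 | step 11 | methyl aryloxyacetate of 20 (ring C oxygen–CH2–CO2Me) | COc1cc(C[C@H](COCc2ccccc2)Oc2c(OC)cc([C@H]3OC[C@H]4[C@@H]3CO[C@@H]4c3cc(OC)c(OCC(=O)OC)c(OC)c3)cc2OC)ccc1OCc1ccccc1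
F4 | step 11 | aryloxyacetic acid of 20 (ring C oxygen–CH2–CO2H) | COc1cc(C[C@H](COCc2ccccc2)Oc2c(OC)cc([C@H]3OC[C@H]4[C@@H]3CO[C@@H]4c3cc(OC)c(OCC(O)=O)c(OC)c3)cc2OC)ccc1OCc1ccccc1
F5 | step 11 | pivalic mixed anhydride of F4 (not isolated) | COc1cc(C[C@H](COCc2ccccc2)Oc2c(OC)cc([C@H]3OC[C@H]4[C@@H]3CO[C@@H]4c3cc(OC)c(OCC(=O)OC(=O)C(C)(C)C)c(OC)c3)cc2OC)ccc1OCc1ccccc1
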